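**Plan**
1. Retrosynthesis: the two angelate C–O bonds (at C2 and C6) are cut first; the C8=C9 alkene is then traced to its C9=C10 isomer and the C6 carbinol to a ketone.
2. The ring bonds C7–C8 and C1–C5 are cut together. C5–C6–C7 is a three-carbon unit with oxygen on its central carbon C6 and with the C4 carbinol next to it, so it is an oxyallyl cation masked as an epoxy enol silane (C4–O–C5 oxirane, C6=C7 silyl enol ether). C1=C10–C9=C8 is a diene held to it by the tether C2–C3–C4.
3. The open chain is cut at the oxirane (from the C4=C5 alkene), at C4=C5 (lactone-templated olefination), at C2–C3 (aldol) and at C1=C10 (Wittig).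
4. Forward: dienal → aldol → lactone → epoxy methyl ketone → enol silane → cyclopentane (ring A) and cycloheptene (ring B) closed together by one (4+3) cycloaddition → reduction, alkene shift, double acylation.
5. Stereochemistry: C2 from the asymmetric aldol; C4 and C5 from the asymmetric epoxidation (C5 with inversion in the key step); C1 from the key step; C6 from hydroxyl-directed reduction; ester geometry from (Z)-angelic acid.

Key step: step 13

Remarks on the chemistry
- Daucane numbering is used for atoms: C1 quaternary ring-fusion carbon (methyl), C2 CH–O of ring A, C3 CH2, C4 C(OH)(iPr), C5 ring-fusion CH, C6 CH–O of ring B, C7 CH2, C8 C(CH3)=, C9 =CH, C10 CH2. The β face is the face of the C1 methyl group. The target is 2α,6α-bis(angeloyloxy)-4β-hydroxydauc-8-ene (5α-H, trans-fused).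
- Assumption: the enolate made with (+)-Ipc2BCl (from (−)-α-pinene) is taken to add to the Si face of aldehyde 3; the antipodal reagent is equally available.
- The C8 configuration drawn for 19–21 is the one expected from suprafacial addition to the (E)-propenyl terminus; it is erased in step 16.

Step 1
Reactants: 1 (E)-but-2-enal; 2 2-(triphenyl-λ5-phosphanylidene)propanal
Product: 3 (2E,4E)-2-methylhexa-2,4-dienal
Conditions: 1 (3 equiv), PhMe, 80 °C
Reagents that add atoms: none
Why: Wittig olefination with a stabilized α-formyl ylide should form the (E)-trisubstituted C1=C10 alkene, which places the future tether carbon C2 trans to C9, while the excess of volatile 1 suppresses a second olefination of 3.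

Step 2
Reactants: 4 3-methylbutan-2-one; 3 (2E,4E)-2-methylhexa-2,4-dienal
Product: 7 (5S,6E,8E)-5-hydroxy-2,6-dimethyldeca-6,8-dien-3-one, via boron enolate 5 (not isolated), via boron aldolate 6 (not isolated)
Conditions: (+)-Ipc2BCl, Et3N, Et2O, −78 °C; 3, −78 → −20 °C; then H2O2, MeOH/H2O (pH 7)
Reagents that add atoms: none
Why: Diisopinocampheylboron-mediated asymmetric aldol reaction of a methyl ketone, in which enolization on the methyl side and a cyclic reagent-controlled transition state should set C2 as S, any minor enantiomer becoming a separable diastereomer after the reagent-controlled epoxidation of step 8.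

Step 3
Reactants: 7 (5S,6E,8E)-5-hydroxy-2,6-dimethyldeca-6,8-dien-3-one; 8 2-(diethoxyphosphoryl)acetic acid
Product: 9 (5S,6E,8E)-2,6-dimethyl-3-oxodeca-6,8-dien-5-yl 2-(diethoxyphosphoryl)acetate
Conditions: DCC, DMAP (cat.), CH2Cl2, 0 °C
Reagents that add atoms: none
Why: Steglich esterification of the secondary alcohol at low temperature with only catalytic DMAP should avoid β-elimination of the β-acyloxy ketone.

Step 4
Reactants: 9 (5S,6E,8E)-2,6-dimethyl-3-oxodeca-6,8-dien-5-yl 2-(diethoxyphosphoryl)acetate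
Product: 10 (6S)-6-[(2E,4E)-hexa-2,4-dien-2-yl]-4-(propan-2-yl)-5,6-dihydro-2H-pyran-2-one
Conditions: LiCl, DBU, MeCN, 0 °C → rt
Reagents that add atoms: none
Why: Intramolecular Horner–Wadsworth–Emmons reaction (Masamune–Roush conditions) onto the isopropyl ketone, in which the six-membered lactone can only hold C3 and C6 cis across the new C4=C5 bond, the geometry the oxirane will need.

Step 5
Reactants: 10 (6S)-6-[(2E,4E)-hexa-2,4-dien-2-yl]-4-(propan-2-yl)-5,6-dihydro-2H-pyran-2-one
Product: 11 (2E,5S,6E,8E)-6-methyl-3-(propan-2-yl)deca-2,6,8-triene-1,5-diol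
Conditions: iBu2AlH (4 equiv), CH2Cl2, −78 → 0 °C
Reagents that add atoms: none
Why: Exhaustive 1,2-reduction of the α,β-unsaturated lactone with diisobutylaluminium hydride should open it to the allylic diol with the ring-derived alkene geometry intact.

Step 6
Reactants: 11 (2E,5S,6E,8E)-6-methyl-3-(propan-2-yl)deca-2,6,8-triene-1,5-diol
Product: 12 (2E,5S,6E,8E)-1,5-bis{[tert-butyl(dimethyl)silyl]oxy}-6-methyl-3-(propan-2-yl)deca-2,6,8-triene
Conditions: tBuMe2SiOTf, 2,6-lutidine, CH2Cl2, −78 → 0 °C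
Reagents that add atoms: tert-butyldimethylsilyl trifluoromethanesulfonate, CC(C)(C)[Si](C)(C)OS(=O)(=O)C(F)(F)F
Why: Silyl triflate silylation should protect both hydroxyls, the hindered secondary dienylic one included.

Step 7
Reactants: 12 (2E,5S,6E,8E)-1,5-bis{[tert-butyl(dimethyl)silyl]oxy}-6-methyl-3-(propan-2-yl)deca-2,6,8-triene
Product: 13 (2E,5S,6E,8E)-5-{[tert-butyl(dimethyl)silyl]oxy}-6-methyl-3-(propan-2-yl)deca-2,6,8-trien-1-ol
Conditions: HF·pyridine, pyridine, THF, 0 °C
Reagents that add atoms: none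
Why: Selective desilylation, since a primary allylic silyl ether is cleaved much faster than the hindered secondary one under buffered HF·pyridine.

Step 8
Reactants: 13 (2E,5S,6E,8E)-5-{[tert-butyl(dimethyl)silyl]oxy}-6-methyl-3-(propan-2-yl)deca-2,6,8-trien-1-ol
Product: 14 [(2R,3R)-3-[(2S,3E,5E)-2-{[tert-butyl(dimethyl)silyl]oxy}-3-methylhepta-3,5-dien-1-yl]-3-(propan-2-yl)oxiran-2-yl]methanol
Conditions: Ti(OiPr)4 (10 mol %), D-(−)-diethyl tartrate (12 mol %), tBuOOH, 4 Å MS, CH2Cl2, −20 °C
Reagents that add atoms: tert-butyl hydroperoxide, CC(C)(C)OO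
Why: Katsuki–Sharpless asymmetric epoxidation under reagent control by the D-(−)-tartrate should give the (2R,3R)-epoxy alcohol (C4 and C5) stereospecifically from the alkene geometry and should leave the diene, which has no free allylic hydroxyl, untouched.

Step 9
Reactants: 14 [(2R,3R)-3-[(2S,3E,5E)-2-{[tert-butyl(dimethyl)silyl]oxy}-3-methylhepta-3,5-dien-1-yl]-3-(propan-2-yl)oxiran-2-yl]methanol
Product: 15 (2S,3R)-3-[(2S,3E,5E)-2-{[tert-butyl(dimethyl)silyl]oxy}-3-methylhepta-3,5-dien-1-yl]-3-(propan-2-yl)oxirane-2-carbaldehyde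
Conditions: Dess–Martin periodinane, CH2Cl2, 0 °C → rt
Reagents that add atoms: none
Why: Dess–Martin oxidation should convert the primary epoxy alcohol into the epoxy aldehyde under near-neutral, non-epimerizing conditions.

Step 10
Reactants: 15 (2S,3R)-3-[(2S,3E,5E)-2-{[tert-butyl(dimethyl)silyl]oxy}-3-methylhepta-3,5-dien-1-yl]-3-(propan-2-yl)oxirane-2-carbaldehyde
Product: 16 1-[(2R,3R)-3-[(2S,3E,5E)-2-{[tert-butyl(dimethyl)silyl]oxy}-3-methylhepta-3,5-dien-1-yl]-3-(propan-2-yl)oxiran-2-yl]ethan-1-ol (mixture of epimers at the new carbinol)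
Conditions: MeMgBr, THF, −78 °C
Reagents that add atoms: methylmagnesium bromide, C[Mg]Br
Why: Grignard 1,2-addition to the aldehyde should be much faster than oxirane opening at −78 °C and brings in C7, the new carbinol configuration being irrelevant because it is oxidized next.

Step 11
Reactants: 16 1-[(2R,3R)-3-[(2S,3E,5E)-2-{[tert-butyl(dimethyl)silyl]oxy}-3-methylhepta-3,5-dien-1-yl]-3-(propan-2-yl)oxiran-2-yl]ethan-1-ol
Product: 17 1-[(2S,3R)-3-[(2S,3E,5E)-2-{[tert-butyl(dimethyl)silyl]oxy}-3-methylhepta-3,5-dien-1-yl]-3-(propan-2-yl)oxiran-2-yl]ethan-1-one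
Conditions: Dess–Martin periodinane, CH2Cl2, rt
Reagents that add atoms: none
Why: Dess–Martin oxidation of the secondary alcohol should give the α,β-epoxy methyl ketone without touching the oxirane or the diene.

Step 12
Reactants: 17 1-[(2S,3R)-3-[(2S,3E,5E)-2-{[tert-butyl(dimethyl)silyl]oxy}-3-methylhepta-3,5-dien-1-yl]-3-(propan-2-yl)oxiran-2-yl]ethan-1-one
Product: 18 triethyl[(1-{(2S,3R)-3-[(2S,3E,5E)-2-{[tert-butyl(dimethyl)silyl]oxy}-3-methylhepta-3,5-dien-1-yl]-3-(propan-2-yl)oxiran-2-yl}ethenyl)oxy]silane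
Conditions: LiN(SiMe3)2, Et3SiCl, THF, −78 °C
Reagents that add atoms: chlorotriethylsilane, CC[Si](Cl)(CC)CC
Why: Silyl enol ether formation by kinetic enolization, which can only occur at the methyl group because the other α-carbon is the oxirane carbon C5.

Step 13
Reactants: 18 triethyl[(1-{(2S,3R)-3-[(2S,3E,5E)-2-{[tert-butyl(dimethyl)silyl]oxy}-3-methylhepta-3,5-dien-1-yl]-3-(propan-2-yl)oxiran-2-yl}ethenyl)oxy]silane
Product: 19 (1S,3R,3aR,6R,8aR)-1-{[tert-butyl(dimethyl)silyl]oxy}-6,8a-dimethyl-3-(propan-2-yl)-3-[(triethylsilyl)oxy]-2,3,3a,5,6,8a-hexahydroazulen-4(1H)-one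
Conditions: Et3SiOTf (10 mol %), CH2Cl2 (0.01 M), −78 °C; then Et3N
Reagents that add atoms: none
Why: The silyl triflate silylates the oxirane oxygen, and the C5–O bond, allylic to the silyl enol ether, ionizes toward a 2-silyloxyallyl (oxyallyl) cation that is captured across the diene termini C1 and C8, after which the C6 oxocarbenium ion releases its silyl group to turn the catalyst over; the closest known reaction type is the silyl triflate-catalysed intramolecular (4+3) cycloaddition of epoxy enol silanes with tethered dienes. Ring A closes by attack of diene carbon C1 on oxirane carbon C5 anti to the departing oxygen (a 5-endo-type oxirane opening made possible by the allylic stabilization at C5), and ring B closes when the enol silane terminus C7 bonds to C8, both bonds forming on one face of the diene in a concerted but asynchronous addition of the allyl cation to the 4π system. C5 is set by inversion at the oxirane carbon, so the retained C4–O bond (4R) and C6 end up cis on ring A. C1 is set by the diene face that the short tether presents, with the C2 silyloxy group lying near the alkene plane and away from the C1 methyl (allylic 1,2-strain), which together should give the trans ring fusion with the C1 methyl cis to the C4 oxygen; C8 follows from the (E)-propenyl geometry and is erased later. The step needs cleavage of C5–O in preference to the tertiary C4–O bond, which the enol silane conjugation and a catalytic non-nucleophilic Lewis acid at low temperature should secure. It also needs a reactive s-cis diene despite the inside C1 methyl, which the cationic, intramolecular character should tolerate, and trans over cis fusion, secured as described.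

Step 14
Reactants: 19 (1S,3R,3aR,6R,8aR)-1-{[tert-butyl(dimethyl)silyl]oxy}-6,8a-dimethyl-3-(propan-2-yl)-3-[(triethylsilyl)oxy]-2,3,3a,5,6,8a-hexahydroazulen-4(1H)-one
Product: 20 (1S,3R,3aR,6R,8aR)-1,3-dihydroxy-6,8a-dimethyl-3-(propan-2-yl)-2,3,3a,5,6,8a-hexahydroazulen-4(1H)-one
Conditions: HF·pyridine, THF, 0 °C → rt
Reagents that add atoms: none
Why: Fluoride-mediated global desilylation under mildly acidic conditions is chosen to avoid the retro-aldol cleavage or β-elimination of the β-hydroxy ketone that basic fluoride could cause.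

Step 15
Reactants: 20 (1S,3R,3aR,6R,8aR)-1,3-dihydroxy-6,8a-dimethyl-3-(propan-2-yl)-2,3,3a,5,6,8a-hexahydroazulen-4(1H)-one
Product: 21 (1S,3R,3aS,4S,6R,8aR)-6,8a-dimethyl-3-(propan-2-yl)-1,2,3,3a,4,5,6,8a-octahydroazulene-1,3,4-triol
Conditions: Me4NBH(OAc)3, MeCN/AcOH (1:1), −30 → 0 °C
Reagents that add atoms: none
Why: Evans–Saksena hydroxyl-directed reduction, in which the β-oriented C4 hydroxyl exchanges onto boron and delivers hydride to the β face of the C6 ketone, should give the 4,6-anti diol, that is the 6α-alcohol (6S in daucane numbering, C4 of the azulene name).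

Step 16
Reactants: 21 (1S,3R,3aS,4S,6R,8aR)-6,8a-dimethyl-3-(propan-2-yl)-1,2,3,3a,4,5,6,8a-octahydroazulene-1,3,4-triol
Product: 22 (1S,3R,3aS,4S,8aR)-6,8a-dimethyl-3-(propan-2-yl)-1,2,3,3a,4,5,8,8a-octahydroazulene-1,3,4-triol
Conditions: RhCl3·3H2O (10 mol %), EtOH, 70 °C, monitored and stopped at full conversion
Reagents that add atoms: none
Why: Rhodium hydride-mediated alkene isomerization (hydrometallation and β-hydride elimination) can move the C9=C10 alkene only toward C8 because C1 is quaternary, gives the more stable trisubstituted C8=C9 alkene, and should be much slower beyond C8 because that would require a tertiary alkyl–rhodium intermediate.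

Step 17
Reactants: 22 (1S,3R,3aS,4S,8aR)-6,8a-dimethyl-3-(propan-2-yl)-1,2,3,3a,4,5,8,8a-octahydroazulene-1,3,4-triol; 23 (2Z)-2-methylbut-2-enoic acid (angelic acid)
Product: 25 (1S,3R,3aS,4S,8aR)-3-hydroxy-6,8a-dimethyl-3-(propan-2-yl)-1,2,3,3a,4,5,8,8a-octahydroazulene-1,4-diyl bis[(2Z)-2-methylbut-2-enoate], via mixed anhydride 24 (not isolated)
Conditions: 23 (6 equiv), 2,4,6-Cl3C6H2COCl, Et3N, PhMe, rt; then 22, 80 °C
Reagents that add atoms: none
Why: Yamaguchi-type esterification through the angelic 2,4,6-trichlorobenzoic mixed anhydride without a nucleophilic catalyst should acylate both secondary hydroxyls (C2 and C6) with the (Z)-geometry kept, while the tertiary C4 hydroxyl should not react.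

**Compound list**
1 | (E)-but-2-enal | C/C=C/C=O | starting material
2 | 2-(triphenyl-λ5-phosphanylidene)propanal | CC(C=O)=P(c1ccccc1)(c1ccccc1)c1ccccc1 | starting material
3 | (2E,4E)-2-methylhexa-2,4-dienal | O=C/C(C)=C/C=C/C | intermediate
4 | 3-methylbutan-2-one | CC(=O)C(C)C | starting material
5 | boron enolate: [(3-methylbut-1-en-2-yl)oxy]bis[(+)-isopinocampheyl]borane | C=C(C(C)C)OB([C@H]1C[C@H]2C[C@@H]([C@@H]1C)C2(C)C)[C@H]1C[C@H]2C[C@@H]([C@@H]1C)C2(C)C | intermediate
6 | boron aldolate: (5S,6E,8E)-5-{[bis((+)-isopinocampheyl)boranyl]oxy}-2,6-dimethyldeca-6,8-dien-3-one | CC(C)C(=O)C[C@H](OB([C@H]1C[C@H]2C[C@@H]([C@@H]1C)C2(C)C)[C@H]1C[C@H]2C[C@@H]([C@@H]1C)C2(C)C)/C(C)=C/C=C/C | intermediate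
7 | (5S,6E,8E)-5-hydroxy-2,6-dimethyldeca-6,8-dien-3-one | CC(C)C(=O)C[C@H](O)/C(C)=C/C=C/C | intermediate
8 | 2-(diethoxyphosphoryl)acetic acid | CCOP(=O)(OCC)CC(=O)O | starting material
9 | (5S,6E,8E)-2,6-dimethyl-3-oxodeca-6,8-dien-5-yl 2-(diethoxyphosphoryl)acetate | CCOP(=O)(OCC)CC(=O)O[C@@H](CC(=O)C(C)C)/C(C)=C/C=C/C | intermediate
10 | (6S)-6-[(2E,4E)-hexa-2,4-dien-2-yl]-4-(propan-2-yl)-5,6-dihydro-2H-pyran-2-one | O=C1C=C(C(C)C)C[C@H](O1)/C(C)=C/C=C/C | intermediate
11 | (2E,5S,6E,8E)-6-methyl-3-(propan-2-yl)deca-2,6,8-triene-1,5-diol | OC/C=C(/C(C)C)C[C@H](O)/C(C)=C/C=C/C | intermediate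
12 | (2E,5S,6E,8E)-1,5-bis{[tert-butyl(dimethyl)silyl]oxy}-6-methyl-3-(propan-2-yl)deca-2,6,8-triene | CC(C)(C)[Si](C)(C)OC/C=C(/C(C)C)C[C@H](O[Si](C)(C)C(C)(C)C)/C(C)=C/C=C/C | intermediate
13 | (2E,5S,6E,8E)-5-{[tert-butyl(dimethyl)silyl]oxy}-6-methyl-3-(propan-2-yl)deca-2,6,8-trien-1-ol | OC/C=C(/C(C)C)C[C@H](O[Si](C)(C)C(C)(C)C)/C(C)=C/C=C/C | intermediate
14 | [(2R,3R)-3-[(2S,3E,5E)-2-{[tert-butyl(dimethyl)silyl]oxy}-3-methylhepta-3,5-dien-1-yl]-3-(propan-2-yl)oxiran-2-yl]methanol | OC[C@H]1O[C@@]1(C(C)C)C[C@H](O[Si](C)(C)C(C)(C)C)/C(C)=C/C=C/C | intermediate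
15 | (2S,3R)-3-[(2S,3E,5E)-2-{[tert-butyl(dimethyl)silyl]oxy}-3-methylhepta-3,5-dien-1-yl]-3-(propan-2-yl)oxirane-2-carbaldehyde | O=C[C@H]1O[C@@]1(C(C)C)C[C@H](O[Si](C)(C)C(C)(C)C)/C(C)=C/C=C/C | intermediate
16 | 1-[(2R,3R)-3-[(2S,3E,5E)-2-{[tert-butyl(dimethyl)silyl]oxy}-3-methylhepta-3,5-dien-1-yl]-3-(propan-2-yl)oxiran-2-yl]ethan-1-ol, carbinol epimers | CC(O)[C@H]1O[C@@]1(C(C)C)C[C@H](O[Si](C)(C)C(C)(C)C)/C(C)=C/C=C/C | intermediate
17 | 1-[(2S,3R)-3-[(2S,3E,5E)-2-{[tert-butyl(dimethyl)silyl]oxy}-3-methylhepta-3,5-dien-1-yl]-3-(propan-2-yl)oxiran-2-yl]ethan-1-one | CC(=O)[C@H]1O[C@@]1(C(C)C)C[C@H](O[Si](C)(C)C(C)(C)C)/C(C)=C/C=C/C | intermediate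
18 | triethyl[(1-{(2S,3R)-3-[(2S,3E,5E)-2-{[tert-butyl(dimethyl)silyl]oxy}-3-methylhepta-3,5-dien-1-yl]-3-(propan-2-yl)oxiran-2-yl}ethenyl)oxy]silane | C=C(O[Si](CC)(CC)CC)[C@H]1O[C@@]1(C(C)C)C[C@H](O[Si](C)(C)C(C)(C)C)/C(C)=C/C=C/C | intermediate
19 | (1S,3R,3aR,6R,8aR)-1-{[tert-butyl(dimethyl)silyl]oxy}-6,8a-dimethyl-3-(propan-2-yl)-3-[(triethylsilyl)oxy]-2,3,3a,5,6,8a-hexahydroazulen-4(1H)-one | O=C1C[C@@H](C)C=C[C@@]2(C)[C@@H](O[Si](C)(C)C(C)(C)C)C[C@@](O[Si](CC)(CC)CC)(C(C)C)[C@H]12 | intermediate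
20 | (1S,3R,3aR,6R,8aR)-1,3-dihydroxy-6,8a-dimethyl-3-(propan-2-yl)-2,3,3a,5,6,8a-hexahydroazulen-4(1H)-one | O=C1C[C@@H](C)C=C[C@@]2(C)[C@@H](O)C[C@@](O)(C(C)C)[C@H]12 | intermediate
21 | (1S,3R,3aS,4S,6R,8aR)-6,8a-dimethyl-3-(propan-2-yl)-1,2,3,3a,4,5,6,8a-octahydroazulene-1,3,4-triol | O[C@H]1C[C@@H](C)C=C[C@@]2(C)[C@@H](O)C[C@@](O)(C(C)C)[C@H]12 | intermediate
22 | (1S,3R,3aS,4S,8aR)-6,8a-dimethyl-3-(propan-2-yl)-1,2,3,3a,4,5,8,8a-octahydroazulene-1,3,4-triol | O[C@H]1CC(C)=CC[C@@]2(C)[C@@H](O)C[C@@](O)(C(C)C)[C@H]12 | intermediate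
23 | (2Z)-2-methylbut-2-enoic acid (angelic acid) | C/C=C(/C)C(=O)O | starting material
24 | (2Z)-2-methylbut-2-enoic 2,4,6-trichlorobenzoic anhydride | C/C=C(/C)C(=O)OC(=O)c1c(Cl)cc(Cl)cc1Cl | intermediate
25 | (1S,3R,3aS,4S,8aR)-3-hydroxy-6,8a-dimethyl-3-(propan-2-yl)-1,2,3,3a,4,5,8,8a-octahydroazulene-1,4-diyl bis[(2Z)-2-methylbut-2-enoate] | C/C=C(/C)C(=O)O[C@H]1CC(C)=CC[C@@]2(C)[C@@H](OC(=O)/C(C)=C\C)C[C@@](O)(C(C)C)[C@H]12 | target

**Totals**
Total step count: 17. Longest linear sequence: 17 steps (1 → 25).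

**Steps most likely to fail**

1. Step 13. The tertiary C4–O bond may ionize instead of C5–O, leading to hydride shift or elimination. The hindered C1 terminus of the diene may fail to form the quaternary centre. The ring fusion may form with poor trans selectivity. The fallback sets out from 17 and comes back at 19; it generates the oxyallyl cation from an α-chloro ketone with base, without a Lewis acid. Reductive opening of 17 with SmI2 (THF/MeOH, −90 °C) should give (4S,6S,7E,9E)-6-{[tert-butyl(dimethyl)silyl]oxy}-4-hydroxy-7-methyl-4-(propan-2-yl)undeca-7,9-dien-2-one F1 with C4 intact. Silylation (Et3SiOTf, 2,6-lutidine) gives its 4-O-triethylsilyl ether F2. Kinetic enolization on the methyl side (LiN(SiMe3)2, Me3SiCl) gives the trimethylsilyl enol ether F3, and N-chlorosuccinimide turns it into the chloromethyl ketone F4. Et3N in CF3CH2OH should then ionize F4 through its enol to the same oxyallyl cation, which adds across the tethered diene to give 19. C5 is then no longer set by inversion, but it is α to the ketone and can be equilibrated toward the trans-fused isomer.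

2. Step 16. The alkene may migrate further, to C7=C8 and on toward the C6 carbinol, or the tertiary alcohol may dehydrate in the warm, slightly acidic medium. The fallback sets out from 21 and comes back at 22; it relocates the alkene by hydration and dehydration instead of by hydride catalysis. Et3SiOTf and 2,6-lutidine give the tris(triethylsilyl) ether of 21 F5. Hydroboration and oxidation (BH3·THF; then H2O2, NaOH) should place the hydroxyl on C9, away from the neopentyl C10, to give the C9 alcohol F6. Burgess dehydration by syn elimination toward the tertiary C8–H should give the C8=C9 tris(triethylsilyl) ether F7; any C10 alcohol could only return the C9=C10 alkene. HF·pyridine then gives 22.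

3. Step 17. The angeloyl group may isomerize to the (E)-tigloyl group during activation, and acylation of the neopentyl C2 hydroxyl may stay incomplete. The fallback sets out from 22 and comes back at 25; it builds the (Z)-alkenes on the esters instead of transferring them. Acylation of both secondary hydroxyls with 2-[bis(2,2,2-trifluoroethoxy)phosphoryl]propanoic acid (DCC, DMAP) gives the bis(phosphonopropanoate) of 22 F8. A double Still–Gennari olefination with acetaldehyde (KN(SiMe3)2, 18-crown-6, THF, −78 °C) should then form both (Z)-2-methylbut-2-enoates and give 25.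

**Further compounds**
F1 | step 13 | (4S,6S,7E,9E)-6-{[tert-butyl(dimethyl)silyl]oxy}-4-hydroxy-7-methyl-4-(propan-2-yl)undeca-7,9-dien-2-one | CC(=O)C[C@](O)(C(C)C)C[C@H](O[Si](C)(C)C(C)(C)C)/C(C)=C/C=C/C
F2 | step 13 | 4-O-triethylsilyl ether of F1 | CC(=O)C[C@](O[Si](CC)(CC)CC)(C(C)C)C[C@H](O[Si](C)(C)C(C)(C)C)/C(C)=C/C=C/C
F3 | step 13 | trimethylsilyl enol ether of F2 (C1=C2 of the undecadienone chain) | C=C(O[Si](C)(C)C)C[C@](O[Si](CC)(CC)CC)(C(C)C)C[C@H](O[Si](C)(C)C(C)(C)C)/C(C)=C/C=C/C
F4 | step 13 | 1-chloro derivative of F2 (chloromethyl ketone) | ClCC(=O)C[C@](O[Si](CC)(CC)CC)(C(C)C)C[C@H](O[Si](C)(C)C(C)(C)C)/C(C)=C/C=C/C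
F5 | step 16 | tris(triethylsilyl) ether of 21 | CC[Si](CC)(CC)O[C@H]1C[C@@H](C)C=C[C@@]2(C)[C@@H](O[Si](CC)(CC)CC)C[C@@](O[Si](CC)(CC)CC)(C(C)C)[C@H]12
F6 | step 16 | C9 alcohol from hydroboration of F5 (C9 configuration not assigned) | CC[Si](CC)(CC)O[C@H]1C[C@@H](C)C(O)C[C@@]2(C)[C@@H](O[Si](CC)(CC)CC)C[C@@](O[Si](CC)(CC)CC)(C(C)C)[C@H]12
F7 | step 16 | tris(triethylsilyl) ether of 22 | CC[Si](CC)(CC)O[C@H]1CC(C)=CC[C@@]2(C)[C@@H](O[Si](CC)(CC)CC)C[C@@](O[Si](CC)(CC)CC)(C(C)C)[C@H]12
F8 | step 17 | 2,6-bis{2-[bis(2,2,2-trifluoroethoxy)phosphoryl]propanoate} of 22 (phosphonate α-carbons as mixtures) | CC(C(=O)O[C@H]1CC(C)=CC[C@@]2(C)[C@@H](OC(=O)C(C)P(=O)(OCC(F)(F)F)OCC(F)(F)F)C[C@@](O)(C(C)C)[C@H]12)P(=O)(OCC(F)(F)F)OCC(F)(F)F
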